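Ring A is numbered C1 (acetyl), C2 (O), C3 (quaternary, methyl and prenyl), C4 (O), C5 (CH2Ar), C6 (C=O); ring B is the arene.
Cuts: the C5–CH2 bond of the methylene bridge (ring A monomer 21 plus aminomethylated ring B unit 25), the C1–acetyl bond, the C4–O bond, the prenyl C=C bond (Wittig, back to a γ-lactone) and last the lactone C2–O bond, which leads to the achiral dienone acid 10.
Forward: ring A is made as a carbocycle by Robinson annulation (propanal, methyl bromoacetate, methyl vinyl ketone) and dehydrogenated; the γ-lactone closes onto it, is opened to the prenyl chain, the ring is oxidised and acetylated, and ring B is joined last.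
Enabling feature: C3 is stereogenic only because the C2–C1 flank differs from the C4–C5 flank, so in 10 the two enone arms are enantiotopic and the CH2CO2H group on C3, a latent prenyl group, can select one of them.
Stereochemistry: C3 is fixed in step 6 by the catalyst's choice of enone arm (cis fusion follows from the tether); afterwards the C2 and C4 oxygens are kept chemically distinct until the acetyl group sits on C1, so no symmetric intermediate is crossed.

Key step: step 6

Assumption: the quinidine-derived thiourea is taken to give the (3aR,7aS) lactone; if the sense of induction is the opposite, its quinine-derived pseudo-enantiomer is used and the route is otherwise unchanged.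

Step 1
Reactants: 1 propanal
Product: 2 (E)-N,N-bis(2-methylpropyl)prop-1-en-1-amine
Conditions: i-Bu2NH, K2CO3, 0 °C → rt; filtration; distillation
Reagents that add atoms: diisobutylamine, CC(C)CNCC(C)C
Why: Condensation of the aldehyde with a hindered secondary amine gives the enamine directly (enamine formation), and the bulky isobutyl groups are chosen because they later disfavour N-alkylation.

Step 2
Reactants: 2 (E)-N,N-bis(2-methylpropyl)prop-1-en-1-amine; 3 methyl bromoacetate
Product: 5 methyl 3-methyl-4-oxobutanoate (racemic), via iminium bromide 4 (not isolated)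
Conditions: MeCN, reflux; then H2O, reflux
Reagents that add atoms: water, O (carbonyl oxygen of 5)
Why: Stork enamine alkylation, in which the enamine β-carbon displaces bromide from the activated α-halo ester and hydrolysis of the iminium salt frees the aldehyde; the new stereocentre is racemic and is erased in step 4.

Step 3
Reactants: 5 methyl 3-methyl-4-oxobutanoate; 6 methyl vinyl ketone
Product: 8 methyl 2-(1-methyl-4-oxocyclohex-2-en-1-yl)acetate (racemic), via Michael adduct 7 (not isolated)
Conditions: H2SO4 (cat.), PhMe, 45 °C → reflux, azeotropic removal of H2O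
Reagents that add atoms: none
Why: Acid-catalysed Robinson annulation, in which the enol of the α-branched aldehyde adds to the enone (Michael addition) and the methyl ketone of 7 condenses onto the now non-enolisable aldehyde (aldol condensation), so that only the 4,4-disubstituted cyclohex-2-enone can form.

Step 4
Reactants: 8 methyl 2-(1-methyl-4-oxocyclohex-2-en-1-yl)acetate
Product: 9 methyl 2-(1-methyl-4-oxocyclohexa-2,5-dien-1-yl)acetate
Conditions: DDQ (1.5 equiv), 1,4-dioxane, reflux
Reagents that add atoms: none
Why: Quinone dehydrogenation of the cyclohexenone through its dienol gives the cross-conjugated dienone, which cannot aromatise because C4 is quaternary and which is achiral, so the racemic centre of 8 disappears on purpose.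

Step 5
Reactants: 9 methyl 2-(1-methyl-4-oxocyclohexa-2,5-dien-1-yl)acetate
Product: 10 2-(1-methyl-4-oxocyclohexa-2,5-dien-1-yl)acetic acid
Conditions: LiOH, THF/H2O, 0 °C; then 1 M HCl to pH 3, 0 °C
Reagents that add atoms: lithium hydroxide, [Li+].[OH-] (carboxyl OH oxygen)
Why: Cold ester saponification and cold acidification free the acid while the hydrated carboxylate has little tendency to lactonise, so the substrate should reach the key step achiral and free of racemic lactone.

Step 6
Reactants: 10 2-(1-methyl-4-oxocyclohexa-2,5-dien-1-yl)acetic acid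
Product: 11 (3aR,7aS)-3a-methyl-3,3a,7,7a-tetrahydro-1-benzofuran-2,6-dione
Conditions: 9-amino(9-deoxy)epi-quinidine-derived N-[3,5-bis(trifluoromethyl)phenyl]thiourea (10 mol %), PhMe, −20 °C; filtration through silica
Reagents that add atoms: none
Why: Proposed new method: the quinuclidine nitrogen of the catalyst deprotonates the acid while the thiourea and the ammonium N–H hold the dienone carbonyl and the carboxylate by hydrogen bonds, the carboxylate oxygen adds to the β-carbon of one enone (C7a of 11, C2 of ring A) and the resulting enol is protonated at C7. The closest known reaction types are the organocatalytic desymmetrising oxa-Michael cyclisation of 4-(2-hydroxyethyl)cyclohexa-2,5-dienones and the bifunctional-base-catalysed oxa-Michael lactonisation of enone carboxylic acids, and the proposal merges the two. The γ-lactone closes in the 5-exo-trig mode, and since the two-atom tether reaches only the face on which it stands the ring fusion must be cis. C3a (C3 of ring A) becomes stereogenic the moment one of the two enantiotopic enone arms is attacked, a choice made by the chiral pocket of the catalyst, and the configuration at C7a follows from it through the cis fusion. The only selectivity asked of the catalyst is thus the choice between two enantiotopic alkenes, and the small steric difference between the methyl group and the acetic acid arm never has to be read. Low temperature, a non-polar solvent and prompt removal of the basic catalyst on silica keep the step under kinetic control, because E1cB loss of the carboxylate would return achiral 10.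

Step 7
Reactants: 11 (3aR,7aS)-3a-methyl-3,3a,7,7a-tetrahydro-1-benzofuran-2,6-dione
Product: 13 (3aR,4S,7aS)-4-hydroxy-3a-methylhexahydro-1-benzofuran-2,6-dione, via boronate 12 (not isolated)
Conditions: B2pin2, CuCl (5 mol %), DPEphos (5 mol %), NaOt-Bu (5 mol %), MeOH (2 equiv), THF, 0 °C; then NaBO3·4H2O, THF/H2O, 0 °C → rt
Reagents that add atoms: bis(pinacolato)diboron, CC1(C)OB(OC1(C)C)B1OC(C)(C)C(C)(C)O1 (boryl group of 12 only); sodium perborate tetrahydrate, [Na+].[O-]OB=O.O.O.O.O (hydroxyl oxygen of 13)
Why: Copper-catalysed conjugate borylation of the enone followed by stereoretentive perborate oxidation of the C–B bond should give the β-hydroxy ketone, the Cu–Bpin species approaching C4 from the convex face (syn to the angular methyl, anti to the lactone ring); C4 later becomes a carbonyl, so its configuration matters only in that a C4 epimer is best removed here.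

Step 8
Reactants: 13 (3aR,4S,7aS)-4-hydroxy-3a-methylhexahydro-1-benzofuran-2,6-dione
Product: 14 (3aS,4S,7aS)-4-{[tert-butyl(dimethyl)silyl]oxy}-3a-methylhexahydro-1-benzofuran-2,6-dione
Conditions: TBSOTf, 2,6-lutidine, CH2Cl2, −78 → 0 °C
Reagents that add atoms: tert-butyldimethylsilyl trifluoromethanesulfonate, CC(C)(C)[Si](C)(C)OS(=O)(=O)C(F)(F)F
Why: Silyl ether protection of the hindered secondary alcohol with a silyl triflate and a non-nucleophilic base marks the C4 oxygen as different from the C7a oxygen, which keeps the two flanks of the quaternary carbon distinguishable in all later intermediates.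

Step 9
Reactants: 14 (3aS,4S,7aS)-4-{[tert-butyl(dimethyl)silyl]oxy}-3a-methylhexahydro-1-benzofuran-2,6-dione
Product: 15 (3aS,4S,7aS)-4-{[tert-butyl(dimethyl)silyl]oxy}-3a-methyloctahydro-1-benzofuran-2,6-diol (epimer mixture at C2 and C6)
Conditions: i-Bu2AlH (2.5 equiv), CH2Cl2, −78 °C; aq. potassium sodium tartrate
Reagents that add atoms: none
Why: At −78 °C i-Bu2AlH reduces the lactone only as far as the lactol and the ketone to the carbinol (hydride reduction), and the two uncontrolled carbinol centres are of no consequence because one becomes an alkene carbon and the other is reoxidised.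

Step 10
Reactants: 15 (3aS,4S,7aS)-4-{[tert-butyl(dimethyl)silyl]oxy}-3a-methyloctahydro-1-benzofuran-2,6-diol
Product: 16 (3S,4S,5S)-5-{[tert-butyl(dimethyl)silyl]oxy}-4-methyl-4-(3-methylbut-2-en-1-yl)cyclohexane-1,3-diol (epimer mixture at C1)
Conditions: i-PrPPh3I (4 equiv), n-BuLi (3.9 equiv), THF, 0 °C; then 15, 0 °C → rt
Reagents that add atoms: isopropyltriphenylphosphonium iodide, CC(C)[P+](c1ccccc1)(c1ccccc1)c1ccccc1.[I-]
Why: Wittig olefination of the open hydroxy-aldehyde form of the lactol with the unstabilised isopropylidene ylide (the excess also serving as base for the two hydroxyls) installs the prenyl group and frees the C3 hydroxyl, and the silyl ether, being trans to that alkoxide, should not migrate to it.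

Step 11
Reactants: 16 (3S,4S,5S)-5-{[tert-butyl(dimethyl)silyl]oxy}-4-methyl-4-(3-methylbut-2-en-1-yl)cyclohexane-1,3-diol
Product: 17 (4R,5S)-5-{[tert-butyl(dimethyl)silyl]oxy}-4-methyl-4-(3-methylbut-2-en-1-yl)cyclohexane-1,3-dione
Conditions: IBX (3 equiv), EtOAc, 75 °C
Reagents that add atoms: none
Why: Oxidation of both secondary alcohols with the pentavalent iodine reagent (IBX oxidation), which is suited to β-hydroxy ketones and spares the active methylene of the resulting β-diketone, gives the enolisable 1,3-dione without touching the silyl ether or the trisubstituted alkene.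

Step 12
Reactants: 17 (4R,5S)-5-{[tert-butyl(dimethyl)silyl]oxy}-4-methyl-4-(3-methylbut-2-en-1-yl)cyclohexane-1,3-dione
Product: 19 (4R,5S)-2-acetyl-5-{[tert-butyl(dimethyl)silyl]oxy}-3-hydroxy-4-methyl-4-(3-methylbut-2-en-1-yl)cyclohex-2-en-1-one, via enol acetate 18 (not isolated)
Conditions: AcOH, DCC, DMAP (0.3 equiv), CH2Cl2, 0 °C → rt
Reagents that add atoms: acetic acid, CC(=O)O
Why: Carbodiimide-mediated O-acetylation of the dione enol followed by DMAP-catalysed O-to-C acyl transfer (enol ester rearrangement) places the acetyl group on C2, the only carbon between the two carbonyls, and so makes the two sides of the quaternary carbon constitutionally different for good.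

Step 13
Reactants: 19 (4R,5S)-2-acetyl-5-{[tert-butyl(dimethyl)silyl]oxy}-3-hydroxy-4-methyl-4-(3-methylbut-2-en-1-yl)cyclohex-2-en-1-one
Product: 20 (4R,5S)-2-acetyl-3,5-dihydroxy-4-methyl-4-(3-methylbut-2-en-1-yl)cyclohex-2-en-1-one
Conditions: HF·pyridine, pyridine, THF, 0 °C → rt
Reagents that add atoms: none
Why: Buffered fluoride cleaves the Si–O bond (desilylation) under conditions mild enough to spare the acid-sensitive prenyl group and to avoid dehydration of the β-hydroxy ketone.

Step 14
Reactants: 20 (4R,5S)-2-acetyl-3,5-dihydroxy-4-methyl-4-(3-methylbut-2-en-1-yl)cyclohex-2-en-1-one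
Product: 21 (4R)-2-acetyl-3,5-dihydroxy-4-methyl-4-(3-methylbut-2-en-1-yl)cyclohexa-2,5-dien-1-one
Conditions: IBX (1.5 equiv), EtOAc, 70 °C
Reagents that add atoms: none
Why: IBX oxidation of the β-hydroxy ketone to the β-diketone completes the trione, which enolises to the acylfilicinic-acid-type dienone; the C5 carbinol centre vanishes and C4 stays stereogenic because C2 carries acetyl and C6 carries hydrogen.

Step 15
Reactants: 22 2,4,6-trihydroxyacetophenone; 23 1-bromo-3-methylbut-2-ene
Product: 24 1-[2,4,6-trihydroxy-3-(3-methylbut-2-en-1-yl)phenyl]ethan-1-one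
Conditions: 10 % aq. KOH, 0 °C → rt (23 as the limiting reagent)
Reagents that add atoms: none
Why: C-alkylation of the ambident phloroglucinol phenoxide with the allylic bromide in water (C-prenylation) favours carbon over oxygen, and a deficit of bromide limits double prenylation.

Step 16
Reactants: 24 1-[2,4,6-trihydroxy-3-(3-methylbut-2-en-1-yl)phenyl]ethan-1-one
Product: 25 1-{3-[(dimethylamino)methyl]-2,4,6-trihydroxy-5-(3-methylbut-2-en-1-yl)phenyl}ethan-1-one
Conditions: Me2N=CH2+ I− (1.0 equiv), Et3N, CH2Cl2, 0 °C → rt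
Reagents that add atoms: dimethylmethylideneammonium iodide, C=[N+](C)C.[I-]
Why: Mannich aminomethylation at the only free ring position with the preformed iminium salt gives the ortho-hydroxybenzylamine and avoids free formaldehyde, which would bridge two arenes.

Step 17
Reactants: 21 (4R)-2-acetyl-3,5-dihydroxy-4-methyl-4-(3-methylbut-2-en-1-yl)cyclohexa-2,5-dien-1-one; 25 1-{3-[(dimethylamino)methyl]-2,4,6-trihydroxy-5-(3-methylbut-2-en-1-yl)phenyl}ethan-1-one
Product: 27 (4R)-2-acetyl-6-{[3-acetyl-2,4,6-trihydroxy-5-(3-methylbut-2-en-1-yl)phenyl]methyl}-3,5-dihydroxy-4-methyl-4-(3-methylbut-2-en-1-yl)cyclohexa-2,5-dien-1-one, via ortho-quinone methide 26 (not isolated)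
Conditions: PhMe, 80 °C, under Ar
Reagents that add atoms: none
Why: Thermal loss of dimethylamine from the ortho-hydroxybenzylamine gives the ortho-quinone methide, which is trapped at its exocyclic carbon by C6 of the vinylogous acid 21 (Michael addition driven by rearomatisation); 25 has no free ring position and cannot dimerise, and the quaternary stereocentre is not touched.

Compound list
1 | propanal | CCC=O | starting material
2 | (E)-N,N-bis(2-methylpropyl)prop-1-en-1-amine | C/C=C/N(CC(C)C)CC(C)C | intermediate
3 | methyl bromoacetate | COC(=O)CBr | starting material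
4 | (4-methoxy-2-methyl-4-oxobutylidene)bis(2-methylpropyl)ammonium bromide (racemic) | COC(=O)CC(C)C=[N+](CC(C)C)CC(C)C.[Br-] | intermediate
5 | methyl 3-methyl-4-oxobutanoate (racemic) | COC(=O)CC(C)C=O | intermediate
6 | methyl vinyl ketone (but-3-en-2-one) | CC(=O)C=C | starting material
7 | methyl 3-formyl-3-methyl-6-oxoheptanoate (racemic) | COC(=O)CC(C)(C=O)CCC(C)=O | intermediate
8 | methyl 2-(1-methyl-4-oxocyclohex-2-en-1-yl)acetate (racemic) | COC(=O)CC1(C)CCC(=O)C=C1 | intermediate
9 | methyl 2-(1-methyl-4-oxocyclohexa-2,5-dien-1-yl)acetate (achiral) | COC(=O)CC1(C)C=CC(=O)C=C1 | intermediate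
10 | 2-(1-methyl-4-oxocyclohexa-2,5-dien-1-yl)acetic acid (achiral) | CC1(CC(=O)O)C=CC(=O)C=C1 | intermediate
11 | (3aR,7aS)-3a-methyl-3,3a,7,7a-tetrahydro-1-benzofuran-2,6-dione (cis-fused) | O=C1C[C@@H]2OC(=O)C[C@]2(C)C=C1 | intermediate
12 | (3aR,4S,7aS)-3a-methyl-4-(4,4,5,5-tetramethyl-1,3,2-dioxaborolan-2-yl)hexahydro-1-benzofuran-2,6-dione | O=C1C[C@@H]2OC(=O)C[C@]2(C)[C@@H](B3OC(C)(C)C(C)(C)O3)C1 | intermediate
13 | (3aR,4S,7aS)-4-hydroxy-3a-methylhexahydro-1-benzofuran-2,6-dione (4-OH cis to the angular methyl) | O=C1C[C@@H]2OC(=O)C[C@]2(C)[C@@H](O)C1 | intermediate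
14 | (3aS,4S,7aS)-4-{[tert-butyl(dimethyl)silyl]oxy}-3a-methylhexahydro-1-benzofuran-2,6-dione | O=C1C[C@@H]2OC(=O)C[C@]2(C)[C@@H](O[Si](C)(C)C(C)(C)C)C1 | intermediate
15 | (3aS,4S,7aS)-4-{[tert-butyl(dimethyl)silyl]oxy}-3a-methyloctahydro-1-benzofuran-2,6-diol (epimers at C2 and C6) | OC1C[C@@H]2OC(O)C[C@]2(C)[C@@H](O[Si](C)(C)C(C)(C)C)C1 | intermediate
16 | (3S,4S,5S)-5-{[tert-butyl(dimethyl)silyl]oxy}-4-methyl-4-(3-methylbut-2-en-1-yl)cyclohexane-1,3-diol (epimers at C1) | OC1C[C@H](O)[C@](C)(CC=C(C)C)[C@@H](O[Si](C)(C)C(C)(C)C)C1 | intermediate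
17 | (4R,5S)-5-{[tert-butyl(dimethyl)silyl]oxy}-4-methyl-4-(3-methylbut-2-en-1-yl)cyclohexane-1,3-dione | O=C1CC(=O)[C@](C)(CC=C(C)C)[C@@H](O[Si](C)(C)C(C)(C)C)C1 | intermediate
18 | (4R,5S)-5-{[tert-butyl(dimethyl)silyl]oxy}-4-methyl-4-(3-methylbut-2-en-1-yl)-3-oxocyclohex-1-en-1-yl acetate (less hindered enol ester; its regioisomer would converge) | CC(=O)OC1=CC(=O)[C@](C)(CC=C(C)C)[C@@H](O[Si](C)(C)C(C)(C)C)C1 | intermediate
19 | (4R,5S)-2-acetyl-5-{[tert-butyl(dimethyl)silyl]oxy}-3-hydroxy-4-methyl-4-(3-methylbut-2-en-1-yl)cyclohex-2-en-1-one | CC(=O)C1=C(O)[C@](C)(CC=C(C)C)[C@@H](O[Si](C)(C)C(C)(C)C)CC1=O | intermediate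
20 | (4R,5S)-2-acetyl-3,5-dihydroxy-4-methyl-4-(3-methylbut-2-en-1-yl)cyclohex-2-en-1-one | CC(=O)C1=C(O)[C@](C)(CC=C(C)C)[C@@H](O)CC1=O | intermediate
21 | (4R)-2-acetyl-3,5-dihydroxy-4-methyl-4-(3-methylbut-2-en-1-yl)cyclohexa-2,5-dien-1-one | CC(=O)C1=C(O)[C@](C)(CC=C(C)C)C(O)=CC1=O | intermediate
22 | 2,4,6-trihydroxyacetophenone | CC(=O)c1c(O)cc(O)cc1O | starting material
23 | 1-bromo-3-methylbut-2-ene (prenyl bromide) | CC(C)=CCBr | starting material
24 | 1-[2,4,6-trihydroxy-3-(3-methylbut-2-en-1-yl)phenyl]ethan-1-one | CC(=O)c1c(O)cc(O)c(CC=C(C)C)c1O | intermediate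
25 | 1-{3-[(dimethylamino)methyl]-2,4,6-trihydroxy-5-(3-methylbut-2-en-1-yl)phenyl}ethan-1-one | CC(=O)c1c(O)c(CN(C)C)c(O)c(CC=C(C)C)c1O | intermediate
26 | 4-acetyl-3,5-dihydroxy-6-methylidene-2-(3-methylbut-2-en-1-yl)cyclohexa-2,4-dien-1-one | C=C1C(=O)C(CC=C(C)C)=C(O)C(C(C)=O)=C1O | intermediate
27 | (4R)-2-acetyl-6-{[3-acetyl-2,4,6-trihydroxy-5-(3-methylbut-2-en-1-yl)phenyl]methyl}-3,5-dihydroxy-4-methyl-4-(3-methylbut-2-en-1-yl)cyclohexa-2,5-dien-1-one | CC(=O)C1=C(O)[C@](C)(CC=C(C)C)C(O)=C(Cc2c(O)c(CC=C(C)C)c(O)c(C(C)=O)c2O)C1=O | target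

Total step count: 17. Longest linear sequence: 15 steps (steps 1–14 and 17); steps 15 and 16 form the two-step branch to 25.

Steps most likely to fail

Step 6. The carboxylate may bind the thiourea so firmly that turnover stalls, or the lactone may reopen by E1cB elimination and lose enantiomeric purity before it is used. The fallback uses known chemistry, sets out from 9 and returns at 14; it replaces the acid nucleophile by an alcohol, for which chiral-phosphoric-acid-catalysed oxa-Michael desymmetrisation of cyclohexadienones is established. i-Bu2AlH reduces the ester and the dienone carbonyl of 9 to 4-(2-hydroxyethyl)-4-methylcyclohexa-2,5-dien-1-ol F1, and MnO2 reoxidises only the doubly allylic alcohol to 4-(2-hydroxyethyl)-4-methylcyclohexa-2,5-dien-1-one F2. A BINOL-derived chiral phosphoric acid, its enantiomer chosen for the sense shown, then closes the cis-fused ether (3aR,7aS)-3a-methyl-2,3,3a,7a-tetrahydro-1-benzofuran-6(7H)-one F3. Conjugate borylation as in step 7 gives (3aR,4S,7aS)-3a-methyl-4-(4,4,5,5-tetramethyl-1,3,2-dioxaborolan-2-yl)hexahydro-1-benzofuran-6(2H)-one F4, and perborate oxidation gives (3aR,4S,7aS)-4-hydroxy-3a-methylhexahydro-1-benzofuran-6(2H)-one F5. TBSOTf and 2,6-lutidine give (3aS,4S,7aS)-4-{[tert-butyl(dimethyl)silyl]oxy}-3a-methylhexahydro-1-benzofuran-6(2H)-one F6, and RuCl3 (cat.)/NaIO4 oxidises the ether CH2 next to oxygen to the lactone carbonyl, which is 14.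

Step 7. The catalytic alkoxide may open the β-acyloxy ketone by E1cB elimination, which at this stage still leads back to achiral material and erodes enantiomeric purity, and borylation next to the quaternary carbon may be slow. The fallback sets out from 11 and returns at 13 and works without base: dimethyldioxirane in acetone epoxidises the enone from the convex face to (3aS,4R,5R,7aS)-4,5-epoxy-3a-methylhexahydro-1-benzofuran-2,6-dione F7, and SmI2 in THF/MeOH at −90 °C cleaves the Cα–O bond of the epoxy ketone reductively to give 13.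

Step 17. Amine loss may be sluggish, and O-alkylation or exchange of the methylene unit between the two phloroglucinol partners may compete with the wanted C–C bond formation. The fallback sets out from 21 (with 24 from step 15) and returns at 27, with the roles of the partners reversed. Me2N=CH2+ I− aminomethylates 21 at C6 to (4R)-2-acetyl-6-[(dimethylamino)methyl]-3,5-dihydroxy-4-methyl-4-(3-methylbut-2-en-1-yl)cyclohexa-2,5-dien-1-one F8. On warming with 24 this loses dimethylamine to (4S)-2-acetyl-3-hydroxy-4-methyl-6-methylidene-4-(3-methylbut-2-en-1-yl)cyclohex-2-ene-1,5-dione F9 (same spatial arrangement, descriptor changed by priority only). The free ring position of 24 then adds to its exocyclic carbon in a Friedel–Crafts-type conjugate addition to give 27.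

Further compounds
F1 | step 6 | 4-(2-hydroxyethyl)-4-methylcyclohexa-2,5-dien-1-ol (cis/trans mixture) | CC1(CCO)C=CC(O)C=C1
F2 | step 6 | 4-(2-hydroxyethyl)-4-methylcyclohexa-2,5-dien-1-one | CC1(CCO)C=CC(=O)C=C1
F3 | step 6 | (3aR,7aS)-3a-methyl-2,3,3a,7a-tetrahydro-1-benzofuran-6(7H)-one | O=C1C[C@@H]2OCC[C@]2(C)C=C1
F4 | step 6 | (3aR,4S,7aS)-3a-methyl-4-(4,4,5,5-tetramethyl-1,3,2-dioxaborolan-2-yl)hexahydro-1-benzofuran-6(2H)-one | O=C1C[C@@H]2OCC[C@]2(C)[C@@H](B3OC(C)(C)C(C)(C)O3)C1
F5 | step 6 | (3aR,4S,7aS)-4-hydroxy-3a-methylhexahydro-1-benzofuran-6(2H)-one | O=C1C[C@@H]2OCC[C@]2(C)[C@@H](O)C1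
F6 | step 6 | (3aS,4S,7aS)-4-{[tert-butyl(dimethyl)silyl]oxy}-3a-methylhexahydro-1-benzofuran-6(2H)-one | O=C1C[C@@H]2OCC[C@]2(C)[C@@H](O[Si](C)(C)C(C)(C)C)C1
F7 | step 7 | (3aS,4R,5R,7aS)-4,5-epoxy-3a-methylhexahydro-1-benzofuran-2,6-dione (oxirane cis to the angular methyl) | O=C1C[C@@H]2OC(=O)C[C@]2(C)[C@H]3O[C@H]31
F8 | step 17 | (4R)-2-acetyl-6-[(dimethylamino)methyl]-3,5-dihydroxy-4-methyl-4-(3-methylbut-2-en-1-yl)cyclohexa-2,5-dien-1-one | CC(=O)C1=C(O)[C@](C)(CC=C(C)C)C(O)=C(CN(C)C)C1=O
F9 | step 17 | (4S)-2-acetyl-3-hydroxy-4-methyl-6-methylidene-4-(3-methylbut-2-en-1-yl)cyclohex-2-ene-1,5-dione | CC(=O)C1=C(O)[C@](C)(CC=C(C)C)C(=O)C(=C)C1=O
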